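## Analysis of the target

Rhuschalcone VI is a bichalcone: two 1-(2,4-dihydroxyphenyl)-3-(4-hydroxyphenyl)prop-2-en-1-one units joined by one biaryl bond. Ring A is the terminal 2,4-dihydroxyphenyl ketone ring and ring B the 4-hydroxyphenyl ring of the first unit, ring C is the central 2,4-dihydroxyphenyl ketone ring and ring D the terminal 4-hydroxyphenyl ring, and the biaryl bond runs from C3 of ring B to C5 of ring C. The molecule has no stereogenic centre, and its only stereo-elements are the two E enone double bonds, which are the thermodynamically preferred geometry. The sensitive groups are six free phenols (oxidation-prone once ionised) and two 2-hydroxyaryl enones, which are Michael acceptors, close to flavanones under acid or base and fragment by retro-aldol cleavage in hot alkali. The difficulty is that the two enone arms are almost identical chemically but sit on different rings of an unsymmetrical biaryl with an oxygen ortho to the axis on each side, so each arm must be made by a step that leaves the other untouched, without a long protecting-group sequence for six phenols. The strategy rests on ring A: its C2 hydroxyl is ortho to the ketone and the enone β-carbon is bonded to C1 of ring B, so the A–B chalcone is the ring-opened isomer of a 7-hydroxyflavanone, which is the 1,4-adduct of a ring B aryl nucleophile and a chromone. While the A–B arm is held in that form, ring C is a free 4-arylresorcinol whose position para to one hydroxyl and ortho to the other (C1 in ketone numbering) is the most nucleophilic carbon in the molecule, so the C–D arm can be added late by Friedel–Crafts acylation.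

## Retrosynthetic reasoning

Target 15 is traced back to flavanone 13 (through the open-chain phenolate 14). No carbon–carbon bond is cut; the ring A 2-hydroxyl is added across the A–B enone to form the O1–C2 bond of a chroman-4-one. This isomer has no A–B Michael acceptor and no free ortho-hydroxy ketone on ring A, so the A–B half is inert while the other half is built. Forward, strong aqueous base must open the ring by retro-oxa-Michael elimination and cold acid must release the chalcone before it can re-close. The C2 stereocentre disappears, so racemic material is sufficient.

Flavanone 13 is cut at the aryl–carbonyl bond on C1 of ring C, giving tetraphenol 11 and the acid 12. This is the one bond whose formation can use innate reactivity. In 11, ring C is a free resorcinol, ring A is deactivated by its ketone and ring B is only a monophenol. Acid 12 brings ring D and the E double bond in one piece. Cutting the enone Cα–Cβ bond instead would require an acetyl group to be carried through every earlier step.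

Tetraphenol 11 comes from its tetrakis(methoxymethyl) ether 10. The four acetals are needed only for the palladium steps. They are removed together before the Lewis-acid step, so that no formaldehyde equivalent is set free next to a free resorcinol under acylation conditions.

Flavanone 10 is cut at the bond between C2 of the heterocycle and C1 of ring B, giving chromone 9 and boronic acid 7. This single bond completes the carbon skeleton of the A–B arm and installs its masked form in the same step. The boron in 7 sits at a position with no ortho substituent, so transmetalation is unhindered. The forward reaction has to be a 1,4-addition that stops at the saturated ketone and does not go on to the flavone.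

Chromone 9 is the methoxymethyl ether of commercial 8. The protection has to leave the base-sensitive pyranone ring intact.

Boronic acid 7 is traced to aryl chloride 6 by carbon–boron for carbon–chlorine exchange. Chlorine is chosen as the placeholder because it survives the biaryl coupling in which a bromide reacts.

Biaryl 6 is cut at the bond between C3 of ring B and C5 of ring C, giving pinacol boronate 3 and bromochloroarene 5. Both halves come from cheap halophenols, and the bromine/chlorine difference in 5 fixes which carbon couples. The boron is placed on the ring C partner as an ester to limit protodeboronation of a 2,4-dioxygenated aryl boron species.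

Boronate 3 comes from bromide 2 and this from commercial 1; 5 comes from commercial 4. These are plain protection and borylation steps.

## Alternatives that were turned down

Alternative 1: The aryl–carbonyl bond at C1 of ring C is cut on a biaryl with no protecting group. Forward, acid 12 would be condensed under the Lewis-acid conditions of step 9 with 4-(5-bromo-2-hydroxyphenyl)benzene-1,3-diol (A2) to give (E)-1-[5-(5-bromo-2-hydroxyphenyl)-2,4-dihydroxyphenyl]-3-(4-hydroxyphenyl)prop-2-en-1-one (A1). In A2, as in 11, ring C is the only resorcinol ring, so the site of acylation is the same. In its favour, this is the same Friedel–Crafts logic as step 9, so on that bond the two plans are equally strong, and A1 is reached in fewer steps than 13 because nothing is protected. Against it, A1 is only half the problem. The ring B bromide, para to a phenol, must still be turned into the whole A–B enone by palladium chemistry on a substrate with four free phenols, a chelating 2-hydroxy ketone and a Michael acceptor. Oxidative addition into a bromide whose para oxygen is ionised under basic coupling conditions is slow, so protection would have to be reintroduced after the fact. The chosen route is longer up to the acylation, but the A–B arm is already in place in a form inert to the Lewis acid, and the last step is an isomerisation and not a cross-coupling on an unprotected polyphenolic enone.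

Alternative 2: The bond between the enone β-carbon and C1 of ring D is cut. Forward, a Heck reaction with a divalent palladium salt reduced in the flask to zerovalent palladium would couple 4-iodophenol (A5) with the vinyl ketone 1-{5-[5-bromo-2-(methoxymethoxy)phenyl]-2,4-bis(methoxymethoxy)phenyl}prop-2-en-1-one (A4). The product would be (E)-1-{5-[5-bromo-2-(methoxymethoxy)phenyl]-2,4-bis(methoxymethoxy)phenyl}-3-(4-hydroxyphenyl)prop-2-en-1-one (A3). In its favour, oxidative addition distinguishes C–I from C–Br cleanly, the E geometry follows from syn insertion and syn β-hydride elimination, and no hot Lewis acid is used; on mildness at the C–D arm it is stronger than step 9. Against it, the aryl vinyl ketone A4 polymerises easily and accepts nucleophiles, including the phenoxide of A5 under basic Heck conditions. Making A4 needs an acylation and a vinyl introduction on protected ring C. A3 still carries the bromide, so a second enone construction on an electron-rich aryl bromide must follow in the presence of the first enone. The final acid removal of the acetals would then be done on two free 2-hydroxyaryl enones that can close to flavanones. The chosen strategy needs one catalytic C–C bond formation for the A–B arm, its product is protected by its own structure, and the acid deprotection is done while no enone is present.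

Alternative 3: The bond between the carbonyl carbon and the α-carbon of the C–D enone is cut. Forward, a chloro-rhodium diene precatalyst with a ferrocene bisphosphine and carbonate base would add the formyl C–H of 5-[5-bromo-2-(methoxymethoxy)phenyl]-2-hydroxy-4-(methoxymethoxy)benzaldehyde (A7) across 1-ethynyl-4-(methoxymethoxy)benzene (A8). The product would be (E)-1-{5-[5-bromo-2-(methoxymethoxy)phenyl]-2-hydroxy-4-(methoxymethoxy)phenyl}-3-[4-(methoxymethoxy)phenyl]prop-2-en-1-one (A6). In its favour, the reaction is fully atom-economic, the directing group is the ring C 2-hydroxyl that the target has anyway, and syn addition gives the E enone; in atom economy it beats every step of the chosen route. Against it, a terminal aryl alkyne can insert with either orientation, giving the linear E enone or the branched 1,1-disubstituted enone, and nothing in A7 or A8 biases this. Decarbonylation of the acyl rhodium hydride competes. A7 needs a formylated ring C with its two oxygens differentiated, which adds steps and regiochemical questions upstream. As in the other two alternatives, the ring B bromide of A6 still has to become the second enone arm. The chosen strategy is less atom-economic but relies on substrate-controlled regiochemistry in both arm-forming steps and ends without a second cross-coupling.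

Key step: step 7

Remark: the ring-opened intermediate of the last step is written as the fully ionised hexapotassium salt; its actual degree of ionisation depends on the excess of KOH and does not affect the outcome after acidification.

## Route

Step 1
Reactants: 1 4-bromoresorcinol (4-bromobenzene-1,3-diol)
Product: 2 1-bromo-2,4-bis(methoxymethoxy)benzene
Conditions: MOMCl, K2CO3, acetone, 0 °C to rt
Reagents that add atoms: chloromethyl methyl ether (MOMCl), COCCl
Why: O-alkylation of both phenoxides by the very electrophilic α-chloro ether (Williamson-type acetal formation); the methoxymethyl ethers remove the acidic hydroxyls for the palladium steps and come off later with acid.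

Step 2
Reactants: 2 1-bromo-2,4-bis(methoxymethoxy)benzene
Product: 3 2-[2,4-bis(methoxymethoxy)phenyl]-4,4,5,5-tetramethyl-1,3,2-dioxaborolane
Conditions: B2pin2, PdCl2[Fe(C5H4PPh2)2] (3 mol %), KOAc, 1,4-dioxane, 90 °C
Reagents that add atoms: bis(pinacolato)diboron, CC1(C)OB(OC1(C)C)B1OC(C)(C)C(C)(C)O1
Why: Miyaura borylation: oxidative addition into the C–Br bond, acetate-assisted transmetalation with the diboron and reductive elimination; the pinacol ester is preferred to the free acid because 2,4-dialkoxyaryl boronic acids protodeboronate easily.

Step 3
Reactants: 4 2-bromo-4-chlorophenol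
Product: 5 2-bromo-4-chloro-1-(methoxymethoxy)benzene
Conditions: MOMCl, K2CO3, acetone, 0 °C to rt
Reagents that add atoms: chloromethyl methyl ether (MOMCl), COCCl
Why: Same O-alkylation as in step 1; both halogens are untouched.

Step 4
Reactants: 3 2-[2,4-bis(methoxymethoxy)phenyl]-4,4,5,5-tetramethyl-1,3,2-dioxaborolane; 5 2-bromo-4-chloro-1-(methoxymethoxy)benzene
Product: 6 5-chloro-2,2',4'-tris(methoxymethoxy)-1,1'-biphenyl
Conditions: Pd(PPh3)4 (5 mol %), 2 M aq K2CO3, 1,4-dioxane, 85 °C
Reagents that add atoms: none
Why: Suzuki–Miyaura coupling; zerovalent palladium with PPh3 inserts into C–Br far faster than into the electron-rich C–Cl bond, so the chlorine is kept as the handle for boron, and one alkoxy group ortho to the new bond on each ring is well tolerated.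

Step 5
Reactants: 6 5-chloro-2,2',4'-tris(methoxymethoxy)-1,1'-biphenyl
Product: 7 {3-[2,4-bis(methoxymethoxy)phenyl]-4-(methoxymethoxy)phenyl}boronic acid
Conditions: B2(OH)4, second-generation XPhos precatalyst chloro(2-dicyclohexylphosphino-2',4',6'-triisopropylbiphenyl)[2-(2'-amino-1,1'-biphenyl)]palladium (2 mol %), XPhos (4 mol %), KOAc, EtOH, 80 °C
Reagents that add atoms: tetrahydroxydiboron, OB(O)B(O)O
Why: Palladium-catalysed borylation of an aryl chloride with tetrahydroxydiboron; the bulky electron-rich biaryl phosphine makes oxidative addition into the deactivated C–Cl bond possible, and the free boronic acid needed for step 7 is obtained directly without an ester cleavage.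

Step 6
Reactants: 8 7-hydroxy-4H-chromen-4-one
Product: 9 7-(methoxymethoxy)-4H-chromen-4-one
Conditions: MOMCl, K2CO3, acetone, rt
Reagents that add atoms: chloromethyl methyl ether (MOMCl), COCCl
Why: O-alkylation of the acidic 7-hydroxyl (a vinylogous acid); carbonate in dry acetone is not nucleophilic enough to open the pyranone ring.

Step 7
Reactants: 9 7-(methoxymethoxy)-4H-chromen-4-one (1.5 equiv); 7 {3-[2,4-bis(methoxymethoxy)phenyl]-4-(methoxymethoxy)phenyl}boronic acid
Product: 10 2-{3-[2,4-bis(methoxymethoxy)phenyl]-4-(methoxymethoxy)phenyl}-7-(methoxymethoxy)chroman-4-one (racemic)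
Conditions: Pd(OCOCF3)2 (10 mol %), 2,2'-bipyridine (12 mol %), NH4PF6 (30 mol %), H2O (5 equiv), ClCH2CH2Cl, 60 °C, N2
Reagents that add atoms: none
Why: The cationic bipyridine complex of divalent palladium takes the aryl group from boron by transmetalation, the chromone C2–C3 double bond inserts syn into the aryl–palladium bond with the aryl going to C2, and the resulting palladium enolate is protonated by water, which returns divalent palladium without any redox change. The closest known reaction type is the conjugate addition of arylboronic acids to chromones and cyclic enones catalysed by divalent palladium with bidentate nitrogen ligands. No ring closes; one C–C bond is formed between C2 of the heterocycle and C1 of ring B. The new C2 stereocentre is formed without control because the ligand is achiral, which is intended since step 10 destroys it. The selectivity needed is 1,4-addition with protonation over oxidative Heck arylation to the flavone: after syn insertion the C2 hydrogen is anti to palladium, so β-hydride elimination is only possible after epimerisation through the enolate, while the cationic enolate is protonated quickly in the wet medium and the nitrogen atmosphere provides no reoxidant for a Heck cycle. The boronic acid has no substituent ortho to boron, so transmetalation is unhindered, and 9 is used in excess because 7 is the valuable partner. The acetals should survive the nearly neutral medium, and partial loss would not matter because step 8 removes all four.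

Step 8
Reactants: 10 2-{3-[2,4-bis(methoxymethoxy)phenyl]-4-(methoxymethoxy)phenyl}-7-(methoxymethoxy)chroman-4-one
Product: 11 2-[3-(2,4-dihydroxyphenyl)-4-hydroxyphenyl]-7-hydroxychroman-4-one (racemic)
Conditions: 1.25 M HCl in MeOH, 50 °C
Reagents that add atoms: none
Why: Acid-catalysed acetal exchange with methanol removes all four methoxymethyl groups as dimethoxymethane; the flavanone is the acid-stable isomer of the chalcone, and deprotecting here keeps formaldehyde equivalents away from the free resorcinol in the Lewis-acid step.

Step 9
Reactants: 11 2-[3-(2,4-dihydroxyphenyl)-4-hydroxyphenyl]-7-hydroxychroman-4-one; 12 (E)-4-hydroxycinnamic acid (1.1 equiv)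
Product: 13 2-(3-{2,4-dihydroxy-5-[(2E)-3-(4-hydroxyphenyl)prop-2-enoyl]phenyl}-4-hydroxyphenyl)-7-hydroxychroman-4-one (racemic)
Conditions: BF3·OEt2 (excess, as medium), 90 °C, N2; then 10% aq NaOAc
Reagents that add atoms: none
Why: Friedel–Crafts (Nencki-type) C-acylation of a resorcinol by a carboxylic acid activated with BF3, a known direct route to 2',4'-dihydroxychalcones; ring C reacts at the carbon para to one hydroxyl and ortho to the other because ring A is deactivated by its ketone, ring B is only a monophenol and the position between the two ring C hydroxyls is hindered. The aqueous acetate work-up breaks any boron chelation of the new ortho-hydroxy ketone, and any acid-induced closure of the new 2-hydroxyaryl enone would be reversed by the base of step 10.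

Step 10
Reactants: 13 2-(3-{2,4-dihydroxy-5-[(2E)-3-(4-hydroxyphenyl)prop-2-enoyl]phenyl}-4-hydroxyphenyl)-7-hydroxychroman-4-one
Product: 15 rhuschalcone VI, via hexapotassium hexaphenolate of rhuschalcone VI 14 (not isolated)
Conditions: 2 M aq KOH, EtOH, N2, rt; then 1 M HCl, 0 °C, to pH 3
Reagents that add atoms: none
Why: Base-induced retro-oxa-Michael (E1cB) opening of the flavanone, with the ring A phenoxide as leaving group and assisted by the para phenoxide of ring B, gives the open-chain phenolate 14 as the E enone; cold acidification protonates it faster than a 2-hydroxyaryl enone lacking a second ortho hydroxyl re-closes. The racemic C2 centre is erased and the E double bond forms as the thermodynamic isomer.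

## Compound list

1 | 4-bromoresorcinol (4-bromobenzene-1,3-diol) | Oc1ccc(Br)c(O)c1 | starting material
2 | 1-bromo-2,4-bis(methoxymethoxy)benzene | COCOc1ccc(Br)c(OCOC)c1 | intermediate
3 | 2-[2,4-bis(methoxymethoxy)phenyl]-4,4,5,5-tetramethyl-1,3,2-dioxaborolane | COCOc1ccc(B2OC(C)(C)C(C)(C)O2)c(OCOC)c1 | intermediate
4 | 2-bromo-4-chlorophenol | Oc1ccc(Cl)cc1Br | starting material
5 | 2-bromo-4-chloro-1-(methoxymethoxy)benzene | COCOc1ccc(Cl)cc1Br | intermediate
6 | 5-chloro-2,2',4'-tris(methoxymethoxy)-1,1'-biphenyl | COCOc1ccc(Cl)cc1-c1ccc(OCOC)cc1OCOC | intermediate
7 | {3-[2,4-bis(methoxymethoxy)phenyl]-4-(methoxymethoxy)phenyl}boronic acid | COCOc1ccc(B(O)O)cc1-c1ccc(OCOC)cc1OCOC | intermediate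
8 | 7-hydroxy-4H-chromen-4-one | O=c1ccoc2cc(O)ccc12 | starting material
9 | 7-(methoxymethoxy)-4H-chromen-4-one | O=c1ccoc2cc(OCOC)ccc12 | intermediate
10 | 2-{3-[2,4-bis(methoxymethoxy)phenyl]-4-(methoxymethoxy)phenyl}-7-(methoxymethoxy)chroman-4-one (racemic) | O=C1CC(c2ccc(OCOC)c(-c3ccc(OCOC)cc3OCOC)c2)Oc2cc(OCOC)ccc12 | intermediate
11 | 2-[3-(2,4-dihydroxyphenyl)-4-hydroxyphenyl]-7-hydroxychroman-4-one (racemic) | O=C1CC(c2ccc(O)c(-c3ccc(O)cc3O)c2)Oc2cc(O)ccc12 | intermediate
12 | (E)-4-hydroxycinnamic acid | O=C(O)/C=C/c1ccc(O)cc1 | starting material
13 | 2-(3-{2,4-dihydroxy-5-[(2E)-3-(4-hydroxyphenyl)prop-2-enoyl]phenyl}-4-hydroxyphenyl)-7-hydroxychroman-4-one (racemic) | O=C1CC(c2ccc(O)c(-c3cc(C(=O)/C=C/c4ccc(O)cc4)c(O)cc3O)c2)Oc2cc(O)ccc12 | intermediate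
14 | hexapotassium hexaphenolate of rhuschalcone VI | [K+].[K+].[K+].[K+].[K+].[K+].O=C(/C=C/c1ccc([O-])c(-c2cc(C(=O)/C=C/c3ccc([O-])cc3)c([O-])cc2[O-])c1)c1ccc([O-])cc1[O-] | intermediate
15 | rhuschalcone VI, (2E)-1-(2,4-dihydroxyphenyl)-3-(3-{2,4-dihydroxy-5-[(2E)-3-(4-hydroxyphenyl)prop-2-enoyl]phenyl}-4-hydroxyphenyl)prop-2-en-1-one | O=C(/C=C/c1ccc(O)c(-c2cc(C(=O)/C=C/c3ccc(O)cc3)c(O)cc2O)c1)c1ccc(O)cc1O | target

## Step count and risk

Total step count: 10. Longest linear sequence: 8 steps (steps 1, 2, 4, 5, 7, 8, 9, 10, from 4-bromoresorcinol).

Step 7 (key step). The most likely failure is protodeboronation of the electron-rich boronic acid in the wet, slightly acidic medium outrunning insertion, because the 7-alkoxy donor makes the chromone a sluggish acceptor. The second is epimerisation of the palladium enolate followed by β-hydride elimination, which leads to the flavone oxidation level and to inactive zerovalent palladium. The fallback sets out from 3 and comes back at 10, building the flavanone by the classical aldol route. Commercial 3-bromo-4-hydroxybenzaldehyde (F1) already carries the ring B oxygen, the future enone β-carbon and a halogen in the required 1,3,4 pattern. F1 is protected with MOMCl and K2CO3 as in step 3 to give 3-bromo-4-(methoxymethoxy)benzaldehyde (F2). Suzuki coupling of F2 with 3 under the conditions of step 4 gives 3-[2,4-bis(methoxymethoxy)phenyl]-4-(methoxymethoxy)benzaldehyde (F3). Commercial 1-(2,4-dihydroxyphenyl)ethan-1-one (F4) is protected selectively at its non-chelated 4-hydroxyl (MOMCl, K2CO3, acetone) to give 1-[2-hydroxy-4-(methoxymethoxy)phenyl]ethan-1-one (F5); the 2-hydroxyl of F4 is held back by its hydrogen bond to the ketone. Claisen–Schmidt condensation of F5 with F3 (KOH, EtOH, rt) gives the protected chalcone (2E)-3-{3-[2,4-bis(methoxymethoxy)phenyl]-4-(methoxymethoxy)phenyl}-1-[2-hydroxy-4-(methoxymethoxy)phenyl]prop-2-en-1-one (F6). F6 is closed by 6-endo oxa-Michael addition with NaOAc in refluxing EtOH to give 10, with unreacted F6 recycled.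

Step 9. The main risks are acid-promoted addition of the resorcinol ring across the cinnamic double bond instead of acylation at the carboxyl group, oligomerisation of 12, and ionisation of the C2–O1 bond of the flavanone under hot Lewis acid, which would lead to intermolecular alkylation. The fallback sets out from 11 and comes back at 15, avoiding both the cinnamic acid and hot BF3. Houben–Hoesch acetylation of ring C (CH3CN, ZnCl2, HCl gas, Et2O, 0 °C) should give 1-{2,4-dihydroxy-5-[2-hydroxy-5-(7-hydroxy-4-oxochroman-2-yl)phenyl]phenyl}ethan-1-iminium chloride (F7). F7 is hydrolysed in warm water to 2-[3-(5-acetyl-2,4-dihydroxyphenyl)-4-hydroxyphenyl]-7-hydroxychroman-4-one (F8). Claisen–Schmidt condensation of F8 with 4-hydroxybenzaldehyde (F9) in 50% aq KOH/EtOH under N2 builds the C–D enone and opens the flavanone in the same flask. F9 is used in excess because its phenoxide is a weak electrophile. Acidification as in step 10 then gives 15.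

Step 10. The risks are incomplete ring opening or re-closure during acidification, retro-aldol fragmentation of either enone in alkali, and air oxidation of the polyphenolate. The fallback sets out from 13 and comes back at 15, trapping the open form covalently. Heating 13 with Ac2O and NaOAc at 120 °C acetylates the phenols and, after enolisation and β-elimination, the liberated ring A oxygen, giving rhuschalcone VI hexaacetate (F10). F10 is neutral and can be purified. Brief methanolysis of F10 (K2CO3, MeOH, 0 °C) followed by dilute HCl releases 15.

Step 5. The risks are hydrodechlorination, homocoupling of the product with unreacted chloride, sluggish oxidative addition into the electron-rich C–Cl bond, and losses on isolating a polar boronic acid. The fallback sets out from 6 and comes back at 7, going through an ester that can be chromatographed. Borylation with B2pin2 (Pd2(dba)3, dba = dibenzylideneacetone, zerovalent palladium; XPhos, KOAc, 1,4-dioxane, 110 °C) gives 2-{3-[2,4-bis(methoxymethoxy)phenyl]-4-(methoxymethoxy)phenyl}-4,4,5,5-tetramethyl-1,3,2-dioxaborolane (F11). Oxidative cleavage of the pinacol unit of F11 (NaIO4, NH4OAc, acetone/H2O, rt) then gives 7 without acid.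

## Further compounds

F1 | step 7 | 3-bromo-4-hydroxybenzaldehyde | O=Cc1ccc(O)c(Br)c1
F2 | step 7 | 3-bromo-4-(methoxymethoxy)benzaldehyde | O=Cc1ccc(OCOC)c(Br)c1
F3 | step 7 | 3-[2,4-bis(methoxymethoxy)phenyl]-4-(methoxymethoxy)benzaldehyde | O=Cc1ccc(OCOC)c(-c2ccc(OCOC)cc2OCOC)c1
F4 | step 7 | 1-(2,4-dihydroxyphenyl)ethan-1-one | CC(=O)c1ccc(O)cc1O
F5 | step 7 | 1-[2-hydroxy-4-(methoxymethoxy)phenyl]ethan-1-one | CC(=O)c1ccc(OCOC)cc1O
F6 | step 7 | (2E)-3-{3-[2,4-bis(methoxymethoxy)phenyl]-4-(methoxymethoxy)phenyl}-1-[2-hydroxy-4-(methoxymethoxy)phenyl]prop-2-en-1-one | O=C(/C=C/c1ccc(OCOC)c(-c2ccc(OCOC)cc2OCOC)c1)c1ccc(OCOC)cc1O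
F7 | step 9 | 1-{2,4-dihydroxy-5-[2-hydroxy-5-(7-hydroxy-4-oxochroman-2-yl)phenyl]phenyl}ethan-1-iminium chloride (racemic) | CC(=[NH2+])c1cc(-c2cc(C3CC(=O)c4ccc(O)cc4O3)ccc2O)c(O)cc1O.[Cl-]
F8 | step 9 | 2-[3-(5-acetyl-2,4-dihydroxyphenyl)-4-hydroxyphenyl]-7-hydroxychroman-4-one (racemic) | CC(=O)c1cc(-c2cc(C3CC(=O)c4ccc(O)cc4O3)ccc2O)c(O)cc1O
F9 | step 9 | 4-hydroxybenzaldehyde | O=Cc1ccc(O)cc1
F10 | step 10 | rhuschalcone VI hexaacetate | O=C(/C=C/c1ccc(OC(C)=O)c(-c2cc(C(=O)/C=C/c3ccc(OC(C)=O)cc3)c(OC(C)=O)cc2OC(C)=O)c1)c1ccc(OC(C)=O)cc1OC(C)=O
F11 | step 5 | 2-{3-[2,4-bis(methoxymethoxy)phenyl]-4-(methoxymethoxy)phenyl}-4,4,5,5-tetramethyl-1,3,2-dioxaborolane | COCOc1ccc(B2OC(C)(C)C(C)(C)O2)cc1-c1ccc(OCOC)cc1OCOC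
A1 | alternative 1 | (E)-1-[5-(5-bromo-2-hydroxyphenyl)-2,4-dihydroxyphenyl]-3-(4-hydroxyphenyl)prop-2-en-1-one | O=C(/C=C/c1ccc(O)cc1)c1cc(-c2cc(Br)ccc2O)c(O)cc1O
A2 | alternative 1 | 4-(5-bromo-2-hydroxyphenyl)benzene-1,3-diol | Oc1ccc(-c2cc(Br)ccc2O)c(O)c1
A3 | alternative 2 | (E)-1-{5-[5-bromo-2-(methoxymethoxy)phenyl]-2,4-bis(methoxymethoxy)phenyl}-3-(4-hydroxyphenyl)prop-2-en-1-one | O=C(/C=C/c1ccc(O)cc1)c1cc(-c2cc(Br)ccc2OCOC)c(OCOC)cc1OCOC
A4 | alternative 2 | 1-{5-[5-bromo-2-(methoxymethoxy)phenyl]-2,4-bis(methoxymethoxy)phenyl}prop-2-en-1-one | C=CC(=O)c1cc(-c2cc(Br)ccc2OCOC)c(OCOC)cc1OCOC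
A5 | alternative 2 | 4-iodophenol | Oc1ccc(I)cc1
A6 | alternative 3 | (E)-1-{5-[5-bromo-2-(methoxymethoxy)phenyl]-2-hydroxy-4-(methoxymethoxy)phenyl}-3-[4-(methoxymethoxy)phenyl]prop-2-en-1-one | O=C(/C=C/c1ccc(OCOC)cc1)c1cc(-c2cc(Br)ccc2OCOC)c(OCOC)cc1O
A7 | alternative 3 | 5-[5-bromo-2-(methoxymethoxy)phenyl]-2-hydroxy-4-(methoxymethoxy)benzaldehyde | O=Cc1cc(-c2cc(Br)ccc2OCOC)c(OCOC)cc1O
A8 | alternative 3 | 1-ethynyl-4-(methoxymethoxy)benzene | C#Cc1ccc(OCOC)cc1
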